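**Retrosynthetic overview**

1. The six-membered carbocycle of the target is a cyclohexa-2,5-dienone whose carbonyl carbon C1 lies para to the quaternary, methoxy-bearing C4 (C2 allyl, C5 OMe). It is a para-quinol methyl ether, that is, a phenol ring after two-electron oxidation and C–O bond formation at the para carbon. It is therefore taken back to the phenol ring of 14, and the side-chain oxygen on Cβ (the CH–O carbon, 1,3 to C4 through Cα, the CHMe carbon) is used as a tether that hands the methoxy group to C4.
2. The last operation is acetylation of the Cβ alcohol (16 → 17). The tether is a 2-methoxyprop-2-yl ketal that leaves as acetone.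
3. The syn Cα/Cβ pair comes from a Felkin–Anh addition of a 3,4-dimethoxyphenyl titanium reagent to the (S)-2-arylpropanal 10. Cα comes from a palladium-catalysed arylation of an Evans propionimide enolate with aryl bromide 5.
4. Aryl bromide 5 comes from 4-bromo-3-methoxyphenol by O-allylation, aromatic Claisen rearrangement (C-allyl ortho to OH) and silylation.
5. Order of rings: both benzene rings are bought; the cyclohexadienone ring is generated last, from the phenol ring, in step 10.

Key step: step 10

Assumption: in the palladium-catalysed arylation of the silyl enolate of the Evans imide the aryl group is taken to enter on the Re face of the enolate α-carbon; if the opposite sense were found, the (4R)-imide would be used.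

Remark: the CHMe carbon is (S) in 8–14 and (R) in 15–17 only because the CIP priorities change when the neighbouring ring carbon becomes oxygenated; its geometry is not altered.

**Route**

Step 1
Reactants: 1 4-bromo-3-methoxyphenol; 2 allyl bromide
Product: 3 1-bromo-2-methoxy-4-(prop-2-en-1-yloxy)benzene
Conditions: K2CO3, acetone, reflux
Reagents that add atoms: none
Why: Williamson etherification of the phenoxide (SN2 on allyl bromide), in which O-alkylation is favoured in acetone with carbonate base.

Step 2
Reactants: 3 1-bromo-2-methoxy-4-(prop-2-en-1-yloxy)benzene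
Product: 4 4-bromo-5-methoxy-2-(prop-2-en-1-yl)phenol
Conditions: PhNEt2, 190 °C
Reagents that add atoms: none
Why: Aromatic Claisen rearrangement ([3,3]-sigmatropic shift, then tautomerization to the phenol), in which the allyl group should migrate mainly to the ortho carbon para to the methoxy group, which is less hindered than the carbon between the two oxygens, the minor regioisomer being removed by chromatography.

Step 3
Reactants: 4 4-bromo-5-methoxy-2-(prop-2-en-1-yl)phenol
Product: 5 [4-bromo-5-methoxy-2-(prop-2-en-1-yl)phenoxy]tri(propan-2-yl)silane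
Conditions: TIPSCl, imidazole, DMF, rt
Reagents that add atoms: chlorotri(propan-2-yl)silane, CC(C)[Si](Cl)(C(C)C)C(C)C
Why: Imidazole-promoted silylation of the phenol masks the acidic OH for the enolate and organometallic steps, and the bulky TIPS ether is chosen to survive them.

Step 4
Reactants: 5 [4-bromo-5-methoxy-2-(prop-2-en-1-yl)phenoxy]tri(propan-2-yl)silane; 6 (4S)-4-benzyl-3-propanoyl-1,3-oxazolidin-2-one
Product: 8 (4S)-4-benzyl-3-[(2S)-2-(2-methoxy-5-(prop-2-en-1-yl)-4-{[tri(propan-2-yl)silyl]oxy}phenyl)propanoyl]-1,3-oxazolidin-2-one, via silyl ketene aminal 7 (not isolated)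
Conditions: 6, LDA, TMSCl, THF, −78 °C → rt; then 5, Pd(dba)2 (cat.), P(t-Bu)3 (cat.), ZnF2, DMF, 80 °C
Reagents that add atoms: none
Why: Palladium-catalysed α-arylation of the silyl ketene N,O-acetal of an Evans imide (zinc fluoride-promoted transmetalation in a neutral medium that should not epimerize the product), in which the aryl group is delivered to the Re face of the enolate α-carbon and so sets the (S) α-aryl centre.

Step 5
Reactants: 8 (4S)-4-benzyl-3-[(2S)-2-(2-methoxy-5-(prop-2-en-1-yl)-4-{[tri(propan-2-yl)silyl]oxy}phenyl)propanoyl]-1,3-oxazolidin-2-one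
Product: 9 (2S)-2-(2-methoxy-5-(prop-2-en-1-yl)-4-{[tri(propan-2-yl)silyl]oxy}phenyl)propan-1-ol
Conditions: LiBH4, H2O (1 equiv), Et2O, 0 °C
Reagents that add atoms: none
Why: Reductive cleavage of the N-acyl oxazolidinone (hydride attack at the exocyclic imide carbonyl) releases the primary alcohol and the auxiliary without touching the α-stereocentre, the silyl ether or the alkene.

Step 6
Reactants: 9 (2S)-2-(2-methoxy-5-(prop-2-en-1-yl)-4-{[tri(propan-2-yl)silyl]oxy}phenyl)propan-1-ol
Product: 10 (2S)-2-(2-methoxy-5-(prop-2-en-1-yl)-4-{[tri(propan-2-yl)silyl]oxy}phenyl)propanal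
Conditions: Dess–Martin periodinane, CH2Cl2, 0 °C; used at once
Reagents that add atoms: none
Why: Dess–Martin oxidation of the primary alcohol under non-basic, non-enolizing conditions, chosen because the α-aryl aldehyde is configurationally labile to base.

Step 7
Reactants: 10 (2S)-2-(2-methoxy-5-(prop-2-en-1-yl)-4-{[tri(propan-2-yl)silyl]oxy}phenyl)propanal; 11 (3,4-dimethoxyphenyl)magnesium bromide
Product: 12 (1R,2S)-1-(3,4-dimethoxyphenyl)-2-(2-methoxy-5-(prop-2-en-1-yl)-4-{[tri(propan-2-yl)silyl]oxy}phenyl)propan-1-ol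
Conditions: 11, ClTi(OiPr)3, THF, −78 → 0 °C; then 10, −78 → −20 °C; aq. NH4Cl
Reagents that add atoms: none
Why: Felkin–Anh-controlled 1,2-addition of an aryltitanium triisopropoxide (made in the flask from 11 and ClTi(OiPr)3) to the α-aryl aldehyde, in which the nucleophile attacks anti to the large aryl substituent and so gives the (1R) carbinol with the syn 1,2-relationship, while the weakly basic titanium reagent should not enolize the aldehyde.

Step 8
Reactants: 12 (1R,2S)-1-(3,4-dimethoxyphenyl)-2-(2-methoxy-5-(prop-2-en-1-yl)-4-{[tri(propan-2-yl)silyl]oxy}phenyl)propan-1-ol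
Product: 13 {4-[(1R,2S)-1-(3,4-dimethoxyphenyl)-1-[(2-methoxypropan-2-yl)oxy]propan-2-yl]-5-methoxy-2-(prop-2-en-1-yl)phenoxy}tri(propan-2-yl)silane
Conditions: 2-methoxypropene, PPTS (cat.), CH2Cl2, 0 °C; Et3N
Reagents that add atoms: 2-methoxypropene, COC(C)=C
Why: Acid-catalysed addition of the secondary alcohol to the enol ether (mixed-ketal formation), which leaves the aryl silyl ether, the alkene and both stereocentres untouched.

Step 9
Reactants: 13 {4-[(1R,2S)-1-(3,4-dimethoxyphenyl)-1-[(2-methoxypropan-2-yl)oxy]propan-2-yl]-5-methoxy-2-(prop-2-en-1-yl)phenoxy}tri(propan-2-yl)silane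
Product: 14 4-[(1R,2S)-1-(3,4-dimethoxyphenyl)-1-[(2-methoxypropan-2-yl)oxy]propan-2-yl]-5-methoxy-2-(prop-2-en-1-yl)phenol
Conditions: TBAF, THF, 0 °C; pH 7 buffer
Reagents that add atoms: none
Why: Fluoride-induced cleavage of the aryl silyl ether (Si–O to Si–F exchange), to which the mixed ketal and the allyl group are inert.

Step 10
Reactants: 14 4-[(1R,2S)-1-(3,4-dimethoxyphenyl)-1-[(2-methoxypropan-2-yl)oxy]propan-2-yl]-5-methoxy-2-(prop-2-en-1-yl)phenol
Product: 16 (4R)-4-[(1R,2R)-1-(3,4-dimethoxyphenyl)-1-hydroxypropan-2-yl]-4,5-dimethoxy-2-(prop-2-en-1-yl)cyclohexa-2,5-dien-1-one, via acetoxy ketal dienone 15 (not isolated)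
Conditions: PhI(OAc)2, NaHCO3, MeCN, −20 → 0 °C; then aq. phosphate buffer (pH 5–6), 0 °C
Reagents that add atoms: none
Why: Proposed new method: ligand exchange of the phenol at iodine(III) and two-electron oxidation give a phenoxonium (aryloxy-λ3-iodane) that is electrophilic at the para carbon C4; the methoxy oxygen of the 2-methoxyprop-2-yl ketal on the Cβ oxygen attacks C4 through a six-membered chair-like transition state, and the resulting oxonium collapses by C–O cleavage to the C4 methyl ether and a 2-alkoxyprop-2-yl cation, which is held as its acetate adduct 15 and hydrolysed to acetone and the free Cβ alcohol on buffered aqueous work-up. The closest known reaction types are the para-alkoxylative dearomatization of 4-alkylphenols with PhI(OAc)2 in methanol and intramolecular aglycon delivery, in which an alkoxy group is passed from a mixed isopropylidene ketal to an oxocarbenium carbon. No ring of the skeleton is closed by a new ring bond: the benzene ring is converted into the cyclohexa-2,5-dienone, and the only closure is the transient six-membered oxonium (6-exo attack of oxygen on the C4 terminus of the cation), which opens again in the same step. The new stereocentre C4 is controlled by the Cα stereocentre: in the cyclic transition state the Cα methyl lies over the unsubstituted C3–H edge of the ring and not over the C5 methoxy group (A1,3 strain), so that oxygen is delivered to the face that gives (4R). The step needs para (ipso) C–O bond formation in preference to capture by acetate or by the dimethoxyphenyl ring, and it needs the ketal to survive until the oxidation; the tether (high effective molarity), the non-fluorinated solvent and the NaHCO3 buffer are meant to secure this.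

Step 11
Reactants: 16 (4R)-4-[(1R,2R)-1-(3,4-dimethoxyphenyl)-1-hydroxypropan-2-yl]-4,5-dimethoxy-2-(prop-2-en-1-yl)cyclohexa-2,5-dien-1-one
Product: 17 (1R,2R)-1-(3,4-dimethoxyphenyl)-2-[(1R)-1,6-dimethoxy-4-oxo-3-(prop-2-en-1-yl)cyclohexa-2,5-dien-1-yl]propyl acetate
Conditions: Ac2O, pyridine, DMAP (cat.), CH2Cl2, 0 °C
Reagents that add atoms: acetic anhydride, CC(=O)OC(C)=O
Why: DMAP-catalysed O-acylation of the secondary alcohol under basic, non-ionizing conditions, so that neither the benzylic centre nor the acid-sensitive dienone is disturbed.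

**Compound list**

1 | 4-bromo-3-methoxyphenol | COc1cc(O)ccc1Br | starting material
2 | allyl bromide (3-bromoprop-1-ene) | C=CCBr | starting material
3 | 1-bromo-2-methoxy-4-(prop-2-en-1-yloxy)benzene | C=CCOc1ccc(Br)c(OC)c1 | intermediate
4 | 4-bromo-5-methoxy-2-(prop-2-en-1-yl)phenol | C=CCc1cc(Br)c(OC)cc1O | intermediate
5 | [4-bromo-5-methoxy-2-(prop-2-en-1-yl)phenoxy]tri(propan-2-yl)silane | C=CCc1cc(Br)c(OC)cc1O[Si](C(C)C)(C(C)C)C(C)C | intermediate
6 | (4S)-4-benzyl-3-propanoyl-1,3-oxazolidin-2-one | CCC(=O)N1[C@@H](Cc2ccccc2)COC1=O | starting material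
7 | (4S)-4-benzyl-3-[(1Z)-1-(trimethylsilyloxy)prop-1-en-1-yl]-1,3-oxazolidin-2-one | C/C=C(\O[Si](C)(C)C)N1[C@@H](Cc2ccccc2)COC1=O | intermediate (not isolated)
8 | (4S)-4-benzyl-3-[(2S)-2-(2-methoxy-5-(prop-2-en-1-yl)-4-{[tri(propan-2-yl)silyl]oxy}phenyl)propanoyl]-1,3-oxazolidin-2-one | C=CCc1cc([C@H](C)C(=O)N2[C@@H](Cc3ccccc3)COC2=O)c(OC)cc1O[Si](C(C)C)(C(C)C)C(C)C | intermediate
9 | (2S)-2-(2-methoxy-5-(prop-2-en-1-yl)-4-{[tri(propan-2-yl)silyl]oxy}phenyl)propan-1-ol | C=CCc1cc([C@H](C)CO)c(OC)cc1O[Si](C(C)C)(C(C)C)C(C)C | intermediate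
10 | (2S)-2-(2-methoxy-5-(prop-2-en-1-yl)-4-{[tri(propan-2-yl)silyl]oxy}phenyl)propanal | C=CCc1cc([C@H](C)C=O)c(OC)cc1O[Si](C(C)C)(C(C)C)C(C)C | intermediate
11 | (3,4-dimethoxyphenyl)magnesium bromide | COc1ccc([Mg]Br)cc1OC | starting material
12 | (1R,2S)-1-(3,4-dimethoxyphenyl)-2-(2-methoxy-5-(prop-2-en-1-yl)-4-{[tri(propan-2-yl)silyl]oxy}phenyl)propan-1-ol | C=CCc1cc([C@H](C)[C@@H](O)c2ccc(OC)c(OC)c2)c(OC)cc1O[Si](C(C)C)(C(C)C)C(C)C | intermediate
13 | {4-[(1R,2S)-1-(3,4-dimethoxyphenyl)-1-[(2-methoxypropan-2-yl)oxy]propan-2-yl]-5-methoxy-2-(prop-2-en-1-yl)phenoxy}tri(propan-2-yl)silane | C=CCc1cc([C@H](C)[C@@H](OC(C)(C)OC)c2ccc(OC)c(OC)c2)c(OC)cc1O[Si](C(C)C)(C(C)C)C(C)C | intermediate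
14 | 4-[(1R,2S)-1-(3,4-dimethoxyphenyl)-1-[(2-methoxypropan-2-yl)oxy]propan-2-yl]-5-methoxy-2-(prop-2-en-1-yl)phenol | C=CCc1cc([C@H](C)[C@@H](OC(C)(C)OC)c2ccc(OC)c(OC)c2)c(OC)cc1O | intermediate
15 | 2-{[(1R,2R)-1-(3,4-dimethoxyphenyl)-2-[(1R)-1,6-dimethoxy-4-oxo-3-(prop-2-en-1-yl)cyclohexa-2,5-dien-1-yl]propyl]oxy}propan-2-yl acetate | C=CCC1=C[C@@](OC)([C@H](C)[C@@H](OC(C)(C)OC(C)=O)c2ccc(OC)c(OC)c2)C(OC)=CC1=O | intermediate (not isolated)
16 | (4R)-4-[(1R,2R)-1-(3,4-dimethoxyphenyl)-1-hydroxypropan-2-yl]-4,5-dimethoxy-2-(prop-2-en-1-yl)cyclohexa-2,5-dien-1-one | C=CCC1=C[C@@](OC)([C@H](C)[C@@H](O)c2ccc(OC)c(OC)c2)C(OC)=CC1=O | intermediate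
17 | (1R,2R)-1-(3,4-dimethoxyphenyl)-2-[(1R)-1,6-dimethoxy-4-oxo-3-(prop-2-en-1-yl)cyclohexa-2,5-dien-1-yl]propyl acetate | C=CCC1=C[C@@](OC)([C@H](C)[C@@H](OC(C)=O)c2ccc(OC)c(OC)c2)C(OC)=CC1=O | target

**Step count and risks**

Total step count: 11. Longest linear sequence: 11 steps (1 → 17).

Steps most likely to fail:

1. Step 10 (Proposed new method). Four processes may spoil it: loss of the acid-labile ketal before the oxidation; capture of the oxidized ring by acetate or by the dimethoxyphenyl ring (C–C spirocyclization) in place of methoxy transfer; poor facial selectivity at C4; and cyclization of the freed Cβ alcohol onto the methoxy-bearing C5 during work-up. The fallback uses known chemistry, sets out from 12 and comes back to the route at 17. Compound 12 is acetylated (Ac2O, pyridine, DMAP) to the silyl ether acetate F1. The silyl group is removed with TBAF buffered with AcOH to give the phenol acetate F2. F2 is then oxidized with PhI(OAc)2 in methanol at 0 °C, the classical para-methoxylative dearomatization of 4-alkylphenols (anodic oxidation in MeOH/LiClO4 is an equivalent). This should give 17 directly, together with the C4 epimer of 17 F3, which would be removed by chromatography. In this variant the face selectivity rests on substrate control alone.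

2. Step 7. The α-aryl aldehyde may enolize and lose configuration before or during the addition, and the Felkin–Anh preference may be incomplete. The fallback sets out from 8 and comes back at 12, avoiding the aldehyde. Imide 8 is transaminated with MeONHMe·HCl/AlMe3 to the Weinreb amide F4. Addition of 11 (THF, 0 °C) gives the aryl ketone F5, which is configurationally more robust than 10. Reagent-controlled reduction with (S)-2-methyl-CBS-oxazaborolidine and catecholborane at low temperature, a non-basic protocol that should not epimerize the α-centre, is then expected to give the (1R) carbinol 12. Here the catalyst has to override the substrate's Felkin preference (which favours the anti alcohol), so this fallback carries its own selectivity risk.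

3. Step 4. The arylation may proceed with low diastereoselectivity or with epimerization of the α-aryl imide, and the fluoride additive or the palladium catalyst may attack the silyl ether or the allyl group. The fallback sets out from 5 and comes back at 8, and moves the stereo-defining event to an enolate alkylation. Commercial (4S)-4-benzyl-3-acetyl-1,3-oxazolidin-2-one is converted (LDA, TMSCl) into the acetyl silyl ketene aminal F6. F6 is coupled with 5 under the palladium/zinc fluoride conditions to the arylacetyl imide F7, a step that creates no stereocentre. Evans methylation (NaHMDS, MeI, THF, −78 °C), in which the chelated Z-enolate is alkylated anti to the benzyl group, gives the (S,S)-2-arylpropanoyl imide F8 (identical to 8). LiBH4 reduction of F8 gives 9. This fallback answers the stereochemical failure, not a failure of the palladium coupling itself.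

**Further compounds**

F1 | step 10 | (1R,2S)-1-(3,4-dimethoxyphenyl)-2-(2-methoxy-5-(prop-2-en-1-yl)-4-{[tri(propan-2-yl)silyl]oxy}phenyl)propyl acetate | C=CCc1cc([C@H](C)[C@@H](OC(C)=O)c2ccc(OC)c(OC)c2)c(OC)cc1O[Si](C(C)C)(C(C)C)C(C)C
F2 | step 10 | (1R,2S)-1-(3,4-dimethoxyphenyl)-2-[4-hydroxy-2-methoxy-5-(prop-2-en-1-yl)phenyl]propyl acetate | C=CCc1cc([C@H](C)[C@@H](OC(C)=O)c2ccc(OC)c(OC)c2)c(OC)cc1O
F3 | step 10 | (1R,2R)-1-(3,4-dimethoxyphenyl)-2-[(1S)-1,6-dimethoxy-4-oxo-3-(prop-2-en-1-yl)cyclohexa-2,5-dien-1-yl]propyl acetate | C=CCC1=C[C@](OC)([C@H](C)[C@@H](OC(C)=O)c2ccc(OC)c(OC)c2)C(OC)=CC1=O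
F4 | step 7 | (2S)-N-methoxy-2-(2-methoxy-5-(prop-2-en-1-yl)-4-{[tri(propan-2-yl)silyl]oxy}phenyl)-N-methylpropanamide | C=CCc1cc([C@H](C)C(=O)N(C)OC)c(OC)cc1O[Si](C(C)C)(C(C)C)C(C)C
F5 | step 7 | (2S)-1-(3,4-dimethoxyphenyl)-2-(2-methoxy-5-(prop-2-en-1-yl)-4-{[tri(propan-2-yl)silyl]oxy}phenyl)propan-1-one | C=CCc1cc([C@H](C)C(=O)c2ccc(OC)c(OC)c2)c(OC)cc1O[Si](C(C)C)(C(C)C)C(C)C
F6 | step 4 | (4S)-4-benzyl-3-[1-(trimethylsilyloxy)ethenyl]-1,3-oxazolidin-2-one | C=C(O[Si](C)(C)C)N1[C@@H](Cc2ccccc2)COC1=O
F7 | step 4 | (4S)-4-benzyl-3-[(2-methoxy-5-(prop-2-en-1-yl)-4-{[tri(propan-2-yl)silyl]oxy}phenyl)acetyl]-1,3-oxazolidin-2-one | C=CCc1cc(CC(=O)N2[C@@H](Cc3ccccc3)COC2=O)c(OC)cc1O[Si](C(C)C)(C(C)C)C(C)C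
F8 | step 4 | (4S)-4-benzyl-3-[(2S)-2-(2-methoxy-5-(prop-2-en-1-yl)-4-{[tri(propan-2-yl)silyl]oxy}phenyl)propanoyl]-1,3-oxazolidin-2-one (identical to 8, here made by methylation) | C=CCc1cc([C@H](C)C(=O)N2[C@@H](Cc3ccccc3)COC2=O)c(OC)cc1O[Si](C(C)C)(C(C)C)C(C)C
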